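## Analysis of the target

Huanglongmycin D (30) is a benzophenone: ring A (C1 to C6) and ring C (C1' to C6') are joined only through one ketone carbon, and there is no further ring. Ring A is substituted on five carbons in a row: acetyl on C1, the CH2CO2H arm on C2, a carboxyl on C4, the aroyl group on C5 and a hydroxyl on C6; only C3 carries hydrogen. Ring C carries the ketone on C1' and hydroxyls on C2' and C6'. There is no stereocentre, and because ring C is symmetric about its C1'–C4' axis, slow rotation at the crowded ketone cannot create isomers. The sensitive points are three: the neighbouring acetyl and CH2CO2H groups, which can condense with each other to a six-membered ring under base or hot acid; the ortho-aroylbenzoic acid, which equilibrates with its hydroxy lactone; and the three free phenols, which are easily oxidised and can condense with the ketone or the C4 carboxyl. The main difficulty is the ketone itself: it has four ortho substituents (C4 and C6 on ring A, C2' and C6' on ring C), and electrophilic acylation of a 1,3-dioxygenated benzene goes para to an oxygen, not to the carbon between the two oxygens. The plan rests on that very carbon. C1', flanked by the oxygens on C2' and C6', is the pattern formed when a vinylketene and an alkoxyalkyne are joined to a phenol: one oxygen comes from the ketene carbonyl, the other from the alkyne, and the carbon between them is the second alkyne carbon, which can be bonded to the future ketone carbon before ring C exists.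

## Retrosynthetic reasoning

**30 from 29.** The three phenols of 30 are taken back to the ethers of keto diacid 29 (two O–ethyl bonds on ring C, one O–methyl bond at C6). Cutting here keeps the phenols capped through every basic and oxidising step and prevents ring C from condensing with ring A. All three ethers sit ortho to a carbonyl group, so one chelating Lewis acid should remove them together while the acids and ketones stay as they are.

**29 from 26.** The ketone between the rings is taken back to a carbinol carbon, which is tied to the C4 carboxyl as the five-membered lactone of 26; the acetyl group returns to its dioxolane and the side-chain acid to its methyl ester. The lactone stores two functions of 30 without an extra atom and turns the crowded ketone carbon into an sp3 carbon. Forward, base must open lactone and ester to dicarboxylate 27, which cannot close back; oxidation in the same flask gives 28, and acid frees the acetyl group.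

**26 from 25.** The O–ethyl bond on the second ring C oxygen is cut. The free phenol of 25 would be the first group attacked in the oxidation that makes the ketone. Ethyl is chosen so that ring C of 26 is symmetric and identical with what a preformed 2,6-diethoxyphenyl nucleophile would give, which is the safety net of the route.

**25 from 17 and 20 (key disconnection).** Ring C is cut at C1'–C2', C2'–C3' and C5'–C6'. C1' and C6' become the two alkyne carbons of 17; C2' to C5' become the four carbons of diazoketone 20 (C2' its carbonyl carbon, C5' its diazo carbon, C3' and C4' its vinyl carbons). This is the only cut in which the bond from ring C to the carbinol carbon exists before ring C does, so no bond is ever made at a di-ortho-substituted arene, and both ring C oxygens arrive in place. Forward, 20 must rearrange to vinylketene 21, which has to add to the alkyne with one orientation and pass through 22, 23 and 24 to the phenol.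

**17 from 13 and 14.** The bond between the carbinol carbon and the alkyne is cut, giving aldehyde 13 and ethoxyethyne 14, used as its lithium salt 15. The aldehyde lies ortho to a methyl ester, so alkoxide 16 closes the lactone by itself and protection of carbinol and carboxyl costs no step. The addition must be faster than proton transfer from the CH2 of the side chain, and the acid-sensitive ynol ether must be isolated gently.

**20 from 18.** The diazo group is placed on the methyl carbon of enone 18 after acyl activation (19). The acid chloride route to diazoketones is closed for a vinyl ketone, because the diazo reagent would add to the C=C bond.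

**13 from 12, and 12 from 10 and 11.** The aldehyde carbon is traced to the vinyl group of 12, and that to aryl iodide 10 and stannane 11. A one-carbon electrophile on a ring-metal species would be shorter, but in 10 the CH2 of the side chain is the most acidic position and would quench any aryl metal or amide base. An aldehyde introduced earlier could not survive the aryne step and could not be told apart from the ketone when that is protected. A vinyl group is inert to both and is unmasked under neutral conditions.

**10 from 9.** The two C–O bonds of the dioxolane are cut. The acetyl group is masked so that acetylide 15 meets one carbonyl electrophile and no enolisable ketone, and so that the photochemical step meets no aryl ketone chromophore with a benzylic C–H beside it.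

**9 from 6 and 7.** Both carbon substituents on C1 and C2 are cut at once (C1–acetyl and C2–CH2). Aryne 8, released from 6, inserts into the bond between the ketone carbon and the α-carbon of β-ketoester 7. This sets acetyl and acetate arm on neighbouring carbons in one step; the methoxy group next to the triple bond sends the nucleophile to the remote aryne carbon, so the acetyl group ends beside the methoxy group, as in 30.

**6 from 4.** The C–I bond at C5 of ring A is cut. Directed magnesiation (5) between ester and methoxy group is done at this stage because 4 has no acidic C–H other than ring positions.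

**4 from 1.** The C–Si and O–S bonds are cut. Bromophenol 1 has bromine exactly where silicon is needed, next to the hydroxyl, and these two carbons define aryne 8; the path runs through 2 and 3.

## Alternatives that were turned down

**Alternative 1: Ring A by Tamura cycloaddition.**
- Disconnection: the C3–C4 and C5–C6 bonds of ring A. This gives a four-carbon piece (C6, C1, C2, C3 with hydroxyl, acetyl and acetate arm) and a two-carbon piece (C4 and C5 with the ester and the whole aroyl group).
- Forward key step: hydroxypyranone A3, the enol form of a C-acetylated glutaconic anhydride, would add across the triple bond of alkynone A2; decarboxylation of the bridged adduct would aromatise ring A to A1, which holds every carbon of 30.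
- For: it is the most convergent plan. The crowded ketone is present in A2 before ring A exists, so no arene is acylated. A1 is only an ester hydrolysis and an ether cleavage from 30, with no change of oxidation level.
- Against: both partners are ambident. A2 accepts at either alkyne carbon (ynone or ynoate) and A3 can react through either α-carbon, so only one of four orientations gives A1 and nothing in the structures enforces it. A3 is a fully enolised β-tricarbonyl compound and a reluctant nucleophile. The ortho-methoxyaryl ynone of A2 can cyclise onto its own methoxy oxygen under nucleophilic conditions.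
- Comparison: on step count and convergence this plan is clearly stronger, at roughly half the steps. The chosen plan offers one built-in director for each ring-forming event (the methoxy group for aryne 8, the ynol ether oxygen for 17), so the position of every substituent can be predicted.

**Alternative 2: Baeyer–Villiger cleavage of an anthraquinone.**
- Disconnection: the C2'–O bond of ring C; the C4 carboxyl carbon of 30 is rejoined in thought to C2', giving the 1,8-dimethoxyanthraquinone A5.
- Forward key step: a strong peroxy acid would add to the quinone carbonyl that has no peri methoxy group, the ring C carbon would migrate to oxygen, and the central ring would grow to the seven-membered lactone A4. Hydrolysis and demethylation would then give 30.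
- For: it follows the likely biogenesis and is short. A5 is flat, rigid and accessible by standard anthraquinone annulations. The hindered ketone and the carboxyl carbon are in place before the key step, and one oxidation creates carboxyl and phenol together.
- Against: the acetyl group of ring A is an aryl methyl ketone, a better substrate for oxygen insertion than a quinone carbonyl conjugated to two arenes, and it cannot be kept as an acetal in acidic peroxide. Conditions forcing enough for the quinone would also hydroxylate the methoxy-bearing rings. The choice between the two quinone carbonyls rests on peri hindrance alone, and the choice of migrating aryl group on a small electronic difference.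
- Comparison: it is shorter and more elegant, and equal to the chosen plan in avoiding acylation of ring C. The chosen plan offers separation of the two ketones: the acetyl group is a dioxolane from step 4 to step 11, and the central carbon is raised from the carbinol level by an oxidation that meets only one alcohol.

**Alternative 3: Ring A from a cyclohexanedione by Michael–Claisen annulation.**
- Disconnection: C4–C5 and C1–C2 of ring A, made on a non-aromatic ring. Aroyl diketone A7 supplies C5, C6, C1 and the benzophenone carbonyl; fumarate A8 supplies C4 with its ester, C3 and C2.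
- Forward key step: the central carbon of A7 adds to A8, and the terminal methyl group then condenses on the far ester and closes the six-membered dione A6.
- For: the cheapest materials and the simplest operation of all four plans. Ring C and the crowded ketone are bought ready-made, and the annulation is plain base chemistry.
- Against: A6 has ring A at the wrong oxidation level and lacks the acetyl group at C1 and the acetate arm at C2. C1 would have to be acylated in a triketone with three acidic sites. C2 would have to change from a carbonyl carbon to an arene carbon bearing a chain. The ring would then have to be dehydrogenated without touching ring C. Throughout, the aroyl group sits on a β-tricarbonyl carbon and can be lost by retro-Claisen cleavage.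
- Comparison: its opening step is more robust and cheaper than any step of the chosen plan. But the sequence after it is longer than the whole chosen route after step 9 and has no controlling element. The chosen plan sets acetyl group and acetate arm in one step on an aromatic ring (step 3) and keeps ring A aromatic throughout.

Key step: step 9

## Route

Remark: compound 1 (methyl 5-bromovanillate) is taken to be a catalogue chemical.
Remark: 30 is achiral; the stereocentres that appear on the way (the lactone carbon of 17 and 22 to 26, the ring carbon of 22) are uncontrolled and are all removed before 30.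

Step 1
Reactants: 1 methyl 3-bromo-4-hydroxy-5-methoxybenzoate
Product: 4 methyl 3-methoxy-4-[(trifluoromethanesulfonyl)oxy]-5-(trimethylsilyl)benzoate, via aryl trimethylsilyl ether 2 (not isolated), via lithium phenolate 3 (not isolated)
Conditions: (Me3Si)2NH, THF, 65 °C, then evaporate; n-BuLi, THF, −100 °C; Tf2O, −100 to −78 °C
Reagents that add atoms: hexamethyldisilazane C[Si](C)(C)N[Si](C)(C)C; trifluoromethanesulfonic anhydride O=S(=O)(OS(=O)(=O)C(F)(F)F)C(F)(F)F
Why: O-silylation, bromine–lithium exchange and retro-Brook O-to-C silyl shift, then triflation, the standard route to 2-silylaryl triflates; at −100 °C exchange should outrun addition to the methyl ester, and the ortho-lithio silyl ether rearranges at once to phenolate 3.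

Step 2
Reactants: 4 methyl 3-methoxy-4-[(trifluoromethanesulfonyl)oxy]-5-(trimethylsilyl)benzoate
Product: 6 methyl 2-iodo-3-methoxy-4-[(trifluoromethanesulfonyl)oxy]-5-(trimethylsilyl)benzoate, via arylmagnesium chloride 5 (not isolated)
Conditions: TMPMgCl·LiCl, THF, −20 to 0 °C; I2, −20 °C to rt
Reagents that add atoms: iodine II
Why: Directed ortho-magnesiation with an amide base that tolerates ester and triflate; the C–H between ester and methoxy group is activated by both, whereas the other ortho C–H has one activating group and is shielded by the SiMe3 group; iodine quench of 5 gives the aryl iodide.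

Step 3
Reactants: 6 methyl 2-iodo-3-methoxy-4-[(trifluoromethanesulfonyl)oxy]-5-(trimethylsilyl)benzoate; 7 methyl 3-oxobutanoate
Product: 9 methyl 4-acetyl-2-iodo-3-methoxy-5-(2-methoxy-2-oxoethyl)benzoate, via aryne 8 (not isolated)
Conditions: CsF, MeCN, 80 °C
Reagents that add atoms: none
Why: Aryne acyl-alkylation: fluoride releases 8, the enolate of 7 attacks the aryne carbon remote from the methoxy group, the aryl anion beside the methoxy group adds to the ketone, and the four-membered alkoxide fragments, leaving acetyl next to OMe and the acetate arm next to C–H.

Step 4
Reactants: 9 methyl 4-acetyl-2-iodo-3-methoxy-5-(2-methoxy-2-oxoethyl)benzoate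
Product: 10 methyl 2-iodo-3-methoxy-5-(2-methoxy-2-oxoethyl)-4-(2-methyl-1,3-dioxolan-2-yl)benzoate
Conditions: Me3SiOCH2CH2OSiMe3, Me3SiOTf (cat.), CH2Cl2, −20 °C to rt
Reagents that add atoms: 1,2-bis(trimethylsilyloxy)ethane C[Si](C)(C)OCCO[Si](C)(C)C
Why: Ketalisation under aprotic silyl triflate catalysis, which is driven by formation of the disiloxane and suits hindered ketones; the iodide, both esters and the acidic CH2 are untouched.

Step 5
Reactants: 10 methyl 2-iodo-3-methoxy-5-(2-methoxy-2-oxoethyl)-4-(2-methyl-1,3-dioxolan-2-yl)benzoate; 11 tributyl(ethenyl)stannane
Product: 12 methyl 2-ethenyl-3-methoxy-5-(2-methoxy-2-oxoethyl)-4-(2-methyl-1,3-dioxolan-2-yl)benzoate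
Conditions: Pd(PPh3)4 (cat.), CuI (cat.), CsF, DMF, 45 °C
Reagents that add atoms: none
Why: Stille coupling on zerovalent palladium, promoted by CuI and fluoride for a di-ortho-substituted aryl iodide; the small vinyl group transfers easily and the near-neutral conditions leave the acidic CH2 and the esters alone.

Step 6
Reactants: 12 methyl 2-ethenyl-3-methoxy-5-(2-methoxy-2-oxoethyl)-4-(2-methyl-1,3-dioxolan-2-yl)benzoate
Product: 13 methyl 2-formyl-3-methoxy-5-(2-methoxy-2-oxoethyl)-4-(2-methyl-1,3-dioxolan-2-yl)benzoate
Conditions: O3, CH2Cl2/MeOH, −78 °C; Me2S, −78 °C to rt
Reagents that add atoms: ozone [O-][O+]=O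
Why: Ozonolysis with reductive work-up; the vinyl group is the only alkene, the arene is electron-poor, and dioxolane and esters are inert.

Step 7
Reactants: 13 methyl 2-formyl-3-methoxy-5-(2-methoxy-2-oxoethyl)-4-(2-methyl-1,3-dioxolan-2-yl)benzoate; 14 ethoxyethyne
Product: 17 methyl 2-[1-(ethoxyethynyl)-7-methoxy-6-(2-methyl-1,3-dioxolan-2-yl)-3-oxo-1,3-dihydroisobenzofuran-5-yl]acetate (racemic), via LiC≡COEt 15 (not isolated), via lithium alkoxide 16 (not isolated)
Conditions: 14, n-BuLi, THF, −78 °C; 13, −78 to 0 °C; aq NaHCO3; Et3N-deactivated silica
Reagents that add atoms: none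
Why: 1,2-Addition of a small acetylide to the aldehyde, which at −78 °C should be faster than proton transfer from the CH2 of the side chain; alkoxide 16 then closes the lactone by 5-exo-trig acyl substitution on the ortho methyl ester; the new stereocentre is formed racemic and needs no control because step 11 oxidises it.

Step 8
Reactants: 18 but-3-en-2-one
Product: 20 1-diazobut-3-en-2-one, via trifluoroacetyl diketone 19 (not isolated)
Conditions: LiN(SiMe3)2, THF, −78 °C; CF3CO2CH2CF3, −78 °C; aq HCl; MsN3, Et3N, H2O, MeCN, rt
Reagents that add atoms: methanesulfonyl azide CS(=O)(=O)N=[N+]=[N-]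
Why: Detrifluoroacetylative diazo transfer: the kinetic enolate on the methyl side is trifluoroacetylated to 19, the sulfonyl azide transfers the diazo group, and the trifluoroacetyl group leaves on the sulfonamide; no diazo reagent that could add to the vinyl group is used.

Step 9
Reactants: 17 methyl 2-[1-(ethoxyethynyl)-7-methoxy-6-(2-methyl-1,3-dioxolan-2-yl)-3-oxo-1,3-dihydroisobenzofuran-5-yl]acetate (racemic); 20 1-diazobut-3-en-2-one
Product: 25 methyl 2-[1-(2-ethoxy-6-hydroxyphenyl)-7-methoxy-6-(2-methyl-1,3-dioxolan-2-yl)-3-oxo-1,3-dihydroisobenzofuran-5-yl]acetate (racemic), via vinylketene 21 (not isolated), via vinylcyclobutenone 22 (not isolated), via dienylketene 23 (not isolated), via cyclohexadienone 24 (not isolated)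
Conditions: 20 (3 equiv, slow addition), ClCH2CH2Cl, hν (365 nm), rt; then 80 °C
Reagents that add atoms: none
Why: Light expels N2 from 20 and the vinyl group migrates to the carbene carbon (Wolff rearrangement), giving vinylketene 21. The alkyne carbon of 17 remote from oxygen, the nucleophilic end of the ynol ether, bonds to the ketene carbonyl carbon and the oxygen-bearing carbon to the ketene α-carbon, a polar (2+2) cycloaddition that forms C1'–C2' and C5'–C6' in cyclobutenone 22. At 80 °C 22 opens by four-electron conrotatory electrocyclic cleavage to dienylketene 23; the opening is reversible, so material that turns the vinyl group outward returns to 22 and is drained through the inward isomer. Ring C is closed by six-electron disrotatory electrocyclisation of 23, which forms C2'–C3' and gives cyclohexadienone 24, and enolisation gives phenol 25. The closest known reaction is the Danheiser benzannulation in its diazoketone form, in which aryl and vinyl diazomethyl ketones are combined with alkoxy- and siloxyalkynes in this way. No stereocentre is set: the ring carbon of 22 that carries the vinyl group becomes sp2, and the lactone carbon stays racemic until it is oxidised in step 11. The selectivity needed is regiochemical, hydroxyl and ethoxy on the two carbons flanking C1', and the polarisation of the ynol ether secures it, since only its β-carbon can attack the electrophilic ketene carbon. Chemoselectivity rests on the dioxolane, which removes the aryl ketone chromophore, and on 365 nm light, which should be absorbed by 20 and not by the benzoate of 17.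

Step 10
Reactants: 25 methyl 2-[1-(2-ethoxy-6-hydroxyphenyl)-7-methoxy-6-(2-methyl-1,3-dioxolan-2-yl)-3-oxo-1,3-dihydroisobenzofuran-5-yl]acetate (racemic)
Product: 26 methyl 2-[1-(2,6-diethoxyphenyl)-7-methoxy-6-(2-methyl-1,3-dioxolan-2-yl)-3-oxo-1,3-dihydroisobenzofuran-5-yl]acetate (racemic)
Conditions: EtI, K2CO3, acetone, 55 °C
Reagents that add atoms: iodoethane CCI
Why: Williamson etherification of the only acidic O–H; K2CO3 is too weak to deprotonate the lactone C–H or the CH2 of the ester, so C-alkylation should not compete.

Step 11
Reactants: 26 methyl 2-[1-(2,6-diethoxyphenyl)-7-methoxy-6-(2-methyl-1,3-dioxolan-2-yl)-3-oxo-1,3-dihydroisobenzofuran-5-yl]acetate (racemic)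
Product: 29 4-acetyl-5-(carboxymethyl)-2-(2,6-diethoxybenzoyl)-3-methoxybenzoic acid, via dipotassium hydroxy dicarboxylate 27 (not isolated), via dipotassium keto dicarboxylate 28 (not isolated)
Conditions: KOH, H2O/t-BuOH, 80 °C; KMnO4, 0 °C to rt; NaHSO3; 2 M HCl, THF, rt
Reagents that add atoms: potassium hydroxide [K+].[OH-]; water O
Why: Saponification opens lactone and ester to 27, in which the carbinol cannot close back; cold alkaline permanganate oxidises the secondary diaryl carbinol, the classical conversion of 3-arylphthalides into 2-aroylbenzoic acids, while the dioxolane shields the acetyl group; aqueous acid then hydrolyses the dioxolane of 28.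

Step 12
Reactants: 29 4-acetyl-5-(carboxymethyl)-2-(2,6-diethoxybenzoyl)-3-methoxybenzoic acid
Product: 30 Huanglongmycin D, 4-acetyl-5-(carboxymethyl)-2-(2,6-dihydroxybenzoyl)-3-hydroxybenzoic acid
Conditions: BBr3 (excess), CH2Cl2, −78 °C to rt; H2O
Reagents that add atoms: none
Why: Lewis-acid cleavage of aryl alkyl ethers; all three ethers are ortho to a carbonyl group that chelates boron, so they should cleave under mild conditions, and aqueous work-up hydrolyses the borates to the free phenols and acids.

## Compound list

1 | methyl 3-bromo-4-hydroxy-5-methoxybenzoate | COC(=O)c1cc(OC)c(O)c(Br)c1 | starting material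
2 | methyl 3-bromo-5-methoxy-4-[(trimethylsilyl)oxy]benzoate | COC(=O)c1cc(OC)c(O[Si](C)(C)C)c(Br)c1 | intermediate
3 | lithium 2-methoxy-4-(methoxycarbonyl)-6-(trimethylsilyl)phenolate | COC(=O)c1cc(OC)c([O-])c([Si](C)(C)C)c1.[Li+] | intermediate
4 | methyl 3-methoxy-4-[(trifluoromethanesulfonyl)oxy]-5-(trimethylsilyl)benzoate | COC(=O)c1cc(OC)c(OS(=O)(=O)C(F)(F)F)c([Si](C)(C)C)c1 | intermediate
5 | {2-methoxy-6-(methoxycarbonyl)-3-[(trifluoromethanesulfonyl)oxy]-4-(trimethylsilyl)phenyl}magnesium chloride (LiCl complex) | COC(=O)c1cc([Si](C)(C)C)c(OS(=O)(=O)C(F)(F)F)c(OC)c1[Mg]Cl | intermediate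
6 | methyl 2-iodo-3-methoxy-4-[(trifluoromethanesulfonyl)oxy]-5-(trimethylsilyl)benzoate | COC(=O)c1cc([Si](C)(C)C)c(OS(=O)(=O)C(F)(F)F)c(OC)c1I | intermediate
7 | methyl 3-oxobutanoate (methyl acetoacetate) | CC(=O)CC(=O)OC | starting material
8 | methyl 4,5-didehydro-2-iodo-3-methoxybenzoate (aryne) | COC(=O)C1=CC#CC(OC)=C1I | intermediate
9 | methyl 4-acetyl-2-iodo-3-methoxy-5-(2-methoxy-2-oxoethyl)benzoate | COC(=O)c1cc(CC(=O)OC)c(C(C)=O)c(OC)c1I | intermediate
10 | methyl 2-iodo-3-methoxy-5-(2-methoxy-2-oxoethyl)-4-(2-methyl-1,3-dioxolan-2-yl)benzoate | COC(=O)c1cc(CC(=O)OC)c(C2(C)OCCO2)c(OC)c1I | intermediate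
11 | tributyl(ethenyl)stannane | C=C[Sn](CCCC)(CCCC)CCCC | starting material
12 | methyl 2-ethenyl-3-methoxy-5-(2-methoxy-2-oxoethyl)-4-(2-methyl-1,3-dioxolan-2-yl)benzoate | COC(=O)c1cc(CC(=O)OC)c(C2(C)OCCO2)c(OC)c1C=C | intermediate
13 | methyl 2-formyl-3-methoxy-5-(2-methoxy-2-oxoethyl)-4-(2-methyl-1,3-dioxolan-2-yl)benzoate | COC(=O)c1cc(CC(=O)OC)c(C2(C)OCCO2)c(OC)c1C=O | intermediate
14 | ethoxyethyne | C#COCC | starting material
15 | (ethoxyethynyl)lithium, LiC≡COEt | [Li]C#COCC | intermediate
16 | lithium 3-ethoxy-1-[2-methoxy-6-(methoxycarbonyl)-4-(2-methoxy-2-oxoethyl)-3-(2-methyl-1,3-dioxolan-2-yl)phenyl]prop-2-yn-1-olate (racemic) | CCOC#CC([O-])c1c(OC)c(C2(C)OCCO2)c(CC(=O)OC)cc1C(=O)OC.[Li+] | intermediate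
17 | methyl 2-[1-(ethoxyethynyl)-7-methoxy-6-(2-methyl-1,3-dioxolan-2-yl)-3-oxo-1,3-dihydroisobenzofuran-5-yl]acetate (racemic) | CCOC#CC4OC(=O)c2cc(CC(=O)OC)c(C3(C)OCCO3)c(OC)c24 | intermediate
18 | but-3-en-2-one (methyl vinyl ketone) | CC(=O)C=C | starting material
19 | 1,1,1-trifluorohex-5-ene-2,4-dione | C=CC(=O)CC(=O)C(F)(F)F | intermediate
20 | 1-diazobut-3-en-2-one | C=CC(=O)C=[N+]=[N-] | intermediate
21 | buta-1,3-dien-1-one (vinylketene) | C=CC=C=O | intermediate
22 | methyl 2-[1-(3-ethenyl-2-ethoxy-4-oxocyclobut-1-en-1-yl)-7-methoxy-6-(2-methyl-1,3-dioxolan-2-yl)-3-oxo-1,3-dihydroisobenzofuran-5-yl]acetate (mixture of diastereomers) | CCOC1=C(C4OC(=O)c2cc(CC(=O)OC)c(C3(C)OCCO3)c(OC)c24)C(=O)C1C=C | intermediate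
23 | methyl 2-{1-[(3E)-3-ethoxy-1-oxohexa-1,3,5-trien-2-yl]-7-methoxy-6-(2-methyl-1,3-dioxolan-2-yl)-3-oxo-1,3-dihydroisobenzofuran-5-yl}acetate (racemic) | CCO/C(C(=C=O)C4OC(=O)c2cc(CC(=O)OC)c(C3(C)OCCO3)c(OC)c24)=C/C=C | intermediate
24 | methyl 2-[1-(2-ethoxy-6-oxocyclohexa-1,3-dien-1-yl)-7-methoxy-6-(2-methyl-1,3-dioxolan-2-yl)-3-oxo-1,3-dihydroisobenzofuran-5-yl]acetate (racemic) | CCOC1=C(C4OC(=O)c2cc(CC(=O)OC)c(C3(C)OCCO3)c(OC)c24)C(=O)CC=C1 | intermediate
25 | methyl 2-[1-(2-ethoxy-6-hydroxyphenyl)-7-methoxy-6-(2-methyl-1,3-dioxolan-2-yl)-3-oxo-1,3-dihydroisobenzofuran-5-yl]acetate (racemic) | CCOc1cccc(O)c1C4OC(=O)c2cc(CC(=O)OC)c(C3(C)OCCO3)c(OC)c24 | intermediate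
26 | methyl 2-[1-(2,6-diethoxyphenyl)-7-methoxy-6-(2-methyl-1,3-dioxolan-2-yl)-3-oxo-1,3-dihydroisobenzofuran-5-yl]acetate (racemic) | CCOc1cccc(OCC)c1C4OC(=O)c2cc(CC(=O)OC)c(C3(C)OCCO3)c(OC)c24 | intermediate
27 | dipotassium 5-(carboxylatomethyl)-2-[(2,6-diethoxyphenyl)(hydroxy)methyl]-3-methoxy-4-(2-methyl-1,3-dioxolan-2-yl)benzoate (racemic) | CCOc1cccc(OCC)c1C(O)c1c(C(=O)[O-])cc(CC(=O)[O-])c(C2(C)OCCO2)c1OC.[K+].[K+] | intermediate
28 | dipotassium 5-(carboxylatomethyl)-2-(2,6-diethoxybenzoyl)-3-methoxy-4-(2-methyl-1,3-dioxolan-2-yl)benzoate | CCOc1cccc(OCC)c1C(=O)c1c(C(=O)[O-])cc(CC(=O)[O-])c(C2(C)OCCO2)c1OC.[K+].[K+] | intermediate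
29 | 4-acetyl-5-(carboxymethyl)-2-(2,6-diethoxybenzoyl)-3-methoxybenzoic acid | CCOc1cccc(OCC)c1C(=O)c1c(C(=O)O)cc(CC(=O)O)c(C(C)=O)c1OC | intermediate
30 | Huanglongmycin D, 4-acetyl-5-(carboxymethyl)-2-(2,6-dihydroxybenzoyl)-3-hydroxybenzoic acid | CC(=O)c1c(CC(=O)O)cc(C(=O)O)c(C(=O)c2c(O)cccc2O)c1O | target

## Step count and risk

Total step count: 12 steps. Longest linear sequence: 11 steps (steps 1 to 7 and 9 to 12); step 8 is a one-step branch that supplies 20.

**Step 9 (key step).** The unsubstituted vinylketene 21 may be consumed by dimerisation and by addition to unreacted 20 faster than it is captured by the alkyne of 17, whose nucleophilicity is lowered by the acyloxy group on the propargylic carbon. In the thermal stage, traces of acid may also hydrate remaining ynol ether. The fallback brings ring C in ready-made and sets out from aldehyde 13. 1,3-Diethoxybenzene is lithiated between its two oxygens with n-BuLi to (2,6-diethoxyphenyl)lithium F1, which may be transmetalated with CeCl3 to lower its basicity. Addition to 13 at −78 °C gives lithium (2,6-diethoxyphenyl)(aryl)methanolate F2, which closes onto the ortho ester on warming and gives 26, where the route is rejoined; steps 7 to 10 fall away. The price is a bulky, basic nucleophile facing a crowded aldehyde, an acidic CH2 and two esters.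

**Step 8.** Enolisation of 18 may be overtaken by Michael oligomerisation of the enone, and 20 may be lost on concentration by dipolar addition of the diazo group of one molecule to the vinyl ketone of another. The fallback makes 21 without diazo chemistry and sets out from 17. (E)-But-2-enoyl chloride and Et3N in toluene at rt undergo 1,4-dehydrochlorination in the presence of 17, and the ketene is trapped as 22. Heating then carries 22 through 23 and 24 to 25, where the route is rejoined. No new compound is made.

**Step 11.** Hydride transfer from the carbinol, which has four ortho substituents, may be slow, so that permanganate begins to attack the benzylic CH2 of the side chain or the electron-rich ring C; carbinol that is left closes back to a lactone on acidification. The fallback oxidises a neutral hydroxy ester and sets out from 26. After saponification to 27 as in step 11 and evaporation, both carboxylates are alkylated with MeI in DMF to the hydroxy diester F3. This is oxidised at once, before it can lactonise, with Dess–Martin periodinane to the keto diester F4. LiOH and then aqueous HCl give 29, where the route is rejoined.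

**Step 7.** Compound 17 may be lost during isolation by hydration of the ynol ether or by ionisation of the propargylic C–O bond, since the lactone carboxylate leaves from a carbon that the ethoxyalkyne stabilises as a cation. Proton transfer from the CH2 of the side chain to 15 may also lower conversion. The fallback separates addition from lactonisation and sets out from 13. Acetylide 15 is added at −78 °C to 13 in the presence of Me3SiCl, so that alkoxide 16 is silylated before it cyclises. The product is the propargylic trimethylsilyl ether F5, which has no leaving group on the propargylic carbon and can be purified and stored. K2CO3 in MeOH at 0 °C, just before the key step, removes silicon; the alkoxide closes to 17, which is filtered through basic alumina and used at once.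

**Step 4.** The carbonyl carbon of the twisted, di-ortho-substituted ketone may be too shielded for ketal formation, or the oxocarbenium ion may be diverted by the neighbouring ester carbonyl into a six-membered pseudo-ester. The fallback builds the dioxolane from the carbonyl oxygen outwards and sets out from 9. With oxirane and BF3·OEt2 in CH2Cl2 the carbonyl oxygen opens the activated epoxide and the alkoxide arm closes intramolecularly, giving 10 directly. No new compound is made.

**Step 1.** n-BuLi or the aryllithium may add to the methyl ester in competition with exchange and silyl migration. The fallback introduces silicon by palladium catalysis and sets out from 1. BnBr and K2CO3 give the benzyl ether F6. Me3SiSiMe3 with Pd2(dba)3, 2-(di-tert-butylphosphino)biphenyl and LiOAc in DMF at 100 °C gives the aryl silane F7. Hydrogenolysis (H2, Pd/C) gives the phenol F8, and Tf2O with pyridine gives 4, where the route is rejoined.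

## Further compounds

F1 | step 9 | (2,6-diethoxyphenyl)lithium | [Li]c1c(OCC)cccc1OCC
F2 | step 9 | lithium (2,6-diethoxyphenyl)[2-methoxy-6-(methoxycarbonyl)-4-(2-methoxy-2-oxoethyl)-3-(2-methyl-1,3-dioxolan-2-yl)phenyl]methanolate (racemic) | CCOc1cccc(OCC)c1C([O-])c1c(OC)c(C2(C)OCCO2)c(CC(=O)OC)cc1C(=O)OC.[Li+]
F0 | step 8 | none | none
F3 | step 11 | methyl 2-[(2,6-diethoxyphenyl)(hydroxy)methyl]-3-methoxy-5-(2-methoxy-2-oxoethyl)-4-(2-methyl-1,3-dioxolan-2-yl)benzoate (racemic) | CCOc1cccc(OCC)c1C(O)c1c(C(=O)OC)cc(CC(=O)OC)c(C2(C)OCCO2)c1OC
F4 | step 11 | methyl 2-(2,6-diethoxybenzoyl)-3-methoxy-5-(2-methoxy-2-oxoethyl)-4-(2-methyl-1,3-dioxolan-2-yl)benzoate | CCOc1cccc(OCC)c1C(=O)c1c(C(=O)OC)cc(CC(=O)OC)c(C2(C)OCCO2)c1OC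
F5 | step 7 | methyl 2-{3-ethoxy-1-[(trimethylsilyl)oxy]prop-2-yn-1-yl}-3-methoxy-5-(2-methoxy-2-oxoethyl)-4-(2-methyl-1,3-dioxolan-2-yl)benzoate (racemic) | CCOC#CC(O[Si](C)(C)C)c1c(OC)c(C2(C)OCCO2)c(CC(=O)OC)cc1C(=O)OC
F0 | step 4 | none | none
F6 | step 1 | methyl 4-(benzyloxy)-3-bromo-5-methoxybenzoate | COC(=O)c1cc(OC)c(OCc2ccccc2)c(Br)c1
F7 | step 1 | methyl 4-(benzyloxy)-3-methoxy-5-(trimethylsilyl)benzoate | COC(=O)c1cc(OC)c(OCc2ccccc2)c([Si](C)(C)C)c1
F8 | step 1 | methyl 4-hydroxy-3-methoxy-5-(trimethylsilyl)benzoate | COC(=O)c1cc(OC)c(O)c([Si](C)(C)C)c1
A1 | alternative 1 | methyl 4-acetyl-2-(2,6-dimethoxybenzoyl)-3-hydroxy-5-(2-methoxy-2-oxoethyl)benzoate | COC(=O)Cc1cc(C(=O)OC)c(C(=O)c2c(OC)cccc2OC)c(O)c1C(C)=O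
A2 | alternative 1 | methyl 4-(2,6-dimethoxyphenyl)-4-oxobut-2-ynoate | COC(=O)C#CC(=O)c1c(OC)cccc1OC
A3 | alternative 1 | methyl 2-(5-acetyl-6-hydroxy-2-oxo-2H-pyran-4-yl)acetate | COC(=O)CC1=CC(=O)OC(O)=C1C(C)=O
A4 | alternative 2 | methyl 2-(9-acetyl-1,10-dimethoxy-6,11-dioxo-6,11-dihydrodibenzo[b,e]oxepin-8-yl)acetate | COC(=O)Cc1cc2C(=O)Oc3cccc(OC)c3C(=O)c2c(OC)c1C(C)=O
A5 | alternative 2 | methyl 2-(3-acetyl-4,5-dimethoxy-9,10-dioxo-9,10-dihydroanthracen-2-yl)acetate | COC(=O)Cc1cc2C(=O)c3cccc(OC)c3C(=O)c2c(OC)c1C(C)=O
A6 | alternative 3 | methyl 2-(2,6-dimethoxybenzoyl)-3,5-dioxocyclohexane-1-carboxylate (racemic, drawn as an enol) | COC(=O)C1CC(=O)CC(O)=C1C(=O)c2c(OC)cccc2OC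
A7 | alternative 3 | 1-(2,6-dimethoxyphenyl)butane-1,3-dione | CC(=O)CC(=O)c1c(OC)cccc1OC
A8 | alternative 3 | dimethyl (2E)-but-2-enedioate (dimethyl fumarate) | COC(=O)/C=C/C(=O)OC
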